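**Retrosynthetic overview**

- The C25 acyl chain (numbered from the ester carbonyl C1 to the methyl C25) is cut at C14–C15 into two primary alkyl radicals. Both come from carboxylic acids by loss of CO2: dodecanoic acid gives the undecyl half, and the mono(2-phenylethyl) ester of pentadecanedioic acid gives the C14 ester half. The forward reaction is a crossed Kolbe electrolysis, an oxidative radical–radical union of two carbons of the same polarity.
- Enabling feature: C14 and C15 are unactivated CH2 groups inside an unbranched (CH2)23 chain. The only functional group, the ester at C1, is twelve methylenes away from C14, and the benzene ring sits behind an O–CH2–CH2 spacer. Nothing stabilises a cation at either carbon and nothing else is oxidised at the anode, so two primary radicals made from carboxylates should simply combine.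
- The half-ester comes from 15-pentadecanolide: ring opening with 2-phenylethanol installs the final ester, and oxidation of the released C15 CH2OH gives the carboxyl that is later expelled as CO2.
- No ring is formed. The 16-membered lactone ring is opened in step 1 and the benzene ring is carried unchanged from 2-phenylethanol.

Key step: step 3

Remark: the target has no stereocentre, so no step needs stereocontrol; 15-pentadecanolide, 2-phenylethanol and dodecanoic acid are taken as commercial.

**Route**

Step 1
Reactants: 1 15-pentadecanolide (oxacyclohexadecan-2-one); 2 2-phenylethanol
Product: 3 2-phenylethyl 15-hydroxypentadecanoate
Conditions: TsOH·H2O (5 mol%), neat 2 (8 equiv), 90 °C; Et3N quench, then excess 2 distilled off in vacuo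
Reagents that add atoms: none
Why: Acid-catalysed transesterification (alcoholysis) of the unstrained macrolactone in a large excess of the primary alcohol should drive the ring-opening equilibrium to the open-chain hydroxy ester, and neutralising the catalyst before the excess alcohol is removed should prevent re-lactonisation or oligomerisation.

Step 2
Reactants: 3 2-phenylethyl 15-hydroxypentadecanoate
Product: 5 15-oxo-15-(2-phenylethoxy)pentadecanoic acid, via 2-phenylethyl 15-oxopentadecanoate 4 (not isolated)
Conditions: TEMPO (0.2 equiv), PhI(OAc)2 (2.5 equiv), CH2Cl2/H2O 2:1, rt
Reagents that add atoms: water, O
Why: TEMPO/PhI(OAc)2 oxidation (oxoammonium-mediated) in the presence of water should take the primary alcohol through aldehyde 4 and its hydrate to the carboxylic acid, while the ester and the unactivated phenyl ring are inert to the oxoammonium salt.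

Step 3
Reactants: 5 15-oxo-15-(2-phenylethoxy)pentadecanoic acid; 6 dodecanoic acid (lauric acid)
Product: 9 2-phenylethyl pentacosanoate, via undecyl radical 7 (not isolated), via 13-[(2-phenylethoxy)carbonyl]tridecyl radical 8 (not isolated)
Conditions: 5 (1 equiv), 6 (6 equiv), KOH (5 mol% of total CO2H), MeOH, 45–50 °C, undivided cell, Pt anode/Pt cathode, constant current ca. 0.25 A cm⁻², periodic polarity reversal, stopped while the electrolyte is still weakly acidic
Reagents that add atoms: none
Why: Crossed Kolbe electrolysis: at the platinum anode at high current density the carboxylates of 5 and 6 are each oxidised by one electron and lose CO2, giving the primary radicals 8 and 7 side by side in the carboxylate layer at the electrode surface, where radical–radical combination forms the C14–C15 bond while the acid protons are reduced to H2 at the cathode. The closest known reaction type is the mixed Kolbe coupling of a fatty acid with an alkyl hydrogen α,ω-alkanedioate, the classical way to lengthen fatty esters. No ring is closed and no stereocentre is created. The step needs cross-coupling over homo-coupling, which is only statistical and is secured by the large excess of cheap 6, so that nearly every radical 8 should be captured by a radical 7; the two homo-dimers (docosane with no ester group and bis(2-phenylethyl) octacosanedioate with two) bracket the mono-ester 9 in polarity and should be removed on silica. It also needs radical combination to win over further oxidation to a cation, which the substrate secures because both radical carbons are unbranched primary CH2 groups with no α-heteroatom, aryl or alkyl substituent. The ester, separated from the reacting carboxyl by thirteen methylenes, and the isolated phenyl ring should survive because the adsorbed carboxylate layer shields other groups from the anode and the electrolyte stays weakly acidic as long as free acid remains, which suppresses methanolysis of the 2-phenylethyl ester.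

**Compound list**

1 | 15-pentadecanolide (oxacyclohexadecan-2-one) | O=C1CCCCCCCCCCCCCCO1 | starting material
2 | 2-phenylethanol | OCCc1ccccc1 | starting material
3 | 2-phenylethyl 15-hydroxypentadecanoate | OCCCCCCCCCCCCCCC(=O)OCCc1ccccc1 | intermediate
4 | 2-phenylethyl 15-oxopentadecanoate | O=CCCCCCCCCCCCCCC(=O)OCCc1ccccc1 | intermediate
5 | 15-oxo-15-(2-phenylethoxy)pentadecanoic acid | OC(=O)CCCCCCCCCCCCCC(=O)OCCc1ccccc1 | intermediate
6 | dodecanoic acid (lauric acid) | CCCCCCCCCCCC(=O)O | starting material
7 | undecyl radical | [CH2]CCCCCCCCCC | intermediate
8 | 13-[(2-phenylethoxy)carbonyl]tridecyl radical | [CH2]CCCCCCCCCCCCC(=O)OCCc1ccccc1 | intermediate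
9 | 2-phenylethyl pentacosanoate | CCCCCCCCCCCCCCCCCCCCCCCCC(=O)OCCc1ccccc1 | target

Total step count: 3
Longest linear sequence: 3 steps (1 → 3 → 5 → 9)

**Steps most likely to fail**

1. Step 3 (crossed Kolbe electrolysis).
   - What may go wrong: statistical radical pairing may divert too much of the half-ester into homo-coupling. Waxy products may film the anode, so that the potential drifts and two-electron (cation-derived) products appear. Slow methanolysis of the 2-phenylethyl ester may set in if the electrolyte turns alkaline near the end.
   - Fallback (sets out from 5, returns at 9): the same C14–C15 bond would be made by a nickel-catalysed decarboxylative alkyl–alkyl cross-coupling, in which each fragment is used once and no methanol is present. Acid 5 would be condensed with N-hydroxyphthalimide (DIC, cat. DMAP, CH2Cl2) to the redox-active ester 1-(1,3-dioxoisoindolin-2-yl) 15-(2-phenylethyl) pentadecanedioate F1. Commercial 1-bromoundecane would be converted with Mg in THF into undecylmagnesium bromide F2, and this with ZnCl2 (0.5 equiv) into diundecylzinc F3. Treating F1 with F3 (2 equiv), NiCl2·glyme (20 mol%) and 4,4'-di-tert-butyl-2,2'-bipyridine (40 mol%) in THF/DMF at rt should give 9 directly; the 2-phenylethyl ester should tolerate the dialkylzinc at this temperature.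

2. Step 1 (ring-opening transesterification).
   - What may go wrong: the alcoholysis is reversible. Ring opening may stay incomplete, and during removal of the excess alcohol the hydroxy ester may re-close or oligomerise by intermolecular transesterification if any catalyst remains active.
   - Fallback (sets out from 1, returns at 3): the ester would be made irreversibly by carboxylate alkylation. Lactone 1 would be saponified (KOH, MeOH/H2O, reflux; then aq. HCl) to 15-hydroxypentadecanoic acid F4. Its potassium carboxylate (K2CO3, DMF, 50 °C) would be alkylated with (2-bromoethyl)benzene in an SN2 esterification that should leave the far less nucleophilic primary hydroxyl untouched, giving 3.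

3. Step 2 (alcohol-to-acid oxidation).
   - What may go wrong: in the two-phase medium the waxy substrate may stall at the aldehyde stage. The aldehyde may also be trapped by unreacted alcohol as a hemiacetal that is oxidised on to a dimeric ester.
   - Fallback (sets out from 1, with 2 as the alcohol partner, returns at 5): the order of oxidation and esterification would be inverted, so that the oxidation runs on a substrate with no other ester. Lactone 1 would be saponified as above to 15-hydroxypentadecanoic acid F4. This would be oxidised in homogeneous solution (TEMPO cat., NaOCl cat., NaClO2, MeCN/phosphate buffer pH 6.7, 35 °C, or alternatively a Jones oxidation) to pentadecanedioic acid F5. F5 (3 equiv) would then be mono-esterified with 2 (1 equiv) under Fischer conditions (cat. TsOH, toluene, Dean–Stark) to give 5; the sparingly soluble excess diacid would be filtered off and recycled, and the small diester fraction removed on silica.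

**Further compounds**

F1 | step 3 | 1-(1,3-dioxoisoindolin-2-yl) 15-(2-phenylethyl) pentadecanedioate | O=C(CCCCCCCCCCCCCC(=O)OCCc1ccccc1)ON1C(=O)c2ccccc2C1=O
F2 | step 3 | undecylmagnesium bromide | CCCCCCCCCCC[Mg]Br
F3 | step 3 | diundecylzinc | CCCCCCCCCCC[Zn]CCCCCCCCCCC
F4 | step 1 | 15-hydroxypentadecanoic acid | OCCCCCCCCCCCCCCC(=O)O
F5 | step 2 | pentadecanedioic acid | OC(=O)CCCCCCCCCCCCCC(=O)O
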